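**Retrosynthetic overview**
- The C3–C1' bond and the O1–C2 bond of the isoflavone are cut together, giving the o-hydroxyaryl enaminone 3 and plain veratrole 4; they are joined by an anodic dehydrogenative cross-coupling/annulation cascade.
- Enabling feature: chromone C3 is the α-carbon of the vinylogous amide O=C4–C3=C2–NMe2 of 3, and C1' of ring B is C4 of veratrole (para to a methoxy group). Both are donor carbons, so the bond is a like-polarity union made by oxidation, and the ortho OH plus the NMe2 leaving group on C2 let ring C close in the same operation.
- Enaminone 3 comes from ketone 2 and DMF dimethyl acetal; 2 comes from 2,4-dihydroxyacetophenone 1 by regioselective O-prenylation.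
- Ring order: ring A is bought (1), ring B is bought (4), and the pyranone ring C is formed last, in the key step.

Key step: step 3

Remark on the chemistry: the target has no stereocentre, and its only non-ring double bond (prenyl) carries two identical methyl groups, so it is a single achiral compound and no stereocontrol is required.

**Step 1**
Reactants: 1 2,4-dihydroxyacetophenone
Product: 2 1-[2-hydroxy-4-(3-methylbut-2-enyloxy)phenyl]ethanone
Conditions: prenyl bromide (1.1 equiv), K2CO3 (1.2 equiv), acetone, reflux
Reagents that add atoms: prenyl bromide (1-bromo-3-methylbut-2-ene), CC(C)=CCBr
Why: Williamson ether synthesis; the 4-OH is the more acidic, free phenol, whereas the 2-OH is held in a hydrogen bond to the acetyl carbonyl, so mono-O-alkylation at O4 is expected and no stereocentre is formed.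

**Step 2**
Reactants: 2 1-[2-hydroxy-4-(3-methylbut-2-enyloxy)phenyl]ethanone
Product: 3 (E)-3-(dimethylamino)-1-[2-hydroxy-4-(3-methylbut-2-enyloxy)phenyl]prop-2-en-1-one
Conditions: DMF-DMA (2 equiv), toluene, 90 °C
Reagents that add atoms: N,N-dimethylformamide dimethyl acetal, COC(OC)N(C)C
Why: Amide-acetal condensation of a methyl ketone (enaminone formation) should give the thermodynamically preferred E vinylogous amide, the chelated phenol being left free and the temperature staying far below that of an aryl prenyl ether Claisen rearrangement.

**Step 3**
Reactants: 3 (E)-3-(dimethylamino)-1-[2-hydroxy-4-(3-methylbut-2-enyloxy)phenyl]prop-2-en-1-one; 4 veratrole (1,2-dimethoxybenzene, 8 equiv)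
Product: 6 7-prenyloxy-3',4'-dimethoxyisoflavone, via 2-(dimethylamino)isoflavanone aminal 5 (not isolated)
Conditions: undivided cell, graphite anode, Pt cathode, constant current (ca. 5 mA/cm2, 2.2 F/mol), n-Bu4NPF6 (0.1 M), 2,6-lutidine (0.5 equiv), HFIP/CH2Cl2 (1:4), rt
Reagents that add atoms: none
Why: Proposed new method: at the carbon anode the vinylogous amide 3 and veratrole 4 (both expected to be oxidised at about +1.2 to +1.5 V vs SCE, far below the trisubstituted prenyl alkene) give a radical cation that is captured by the other, neutral partner, and on either path the bond forms between the α-carbon of the enaminone (its only nucleophilic carbon and the site of highest spin density in its radical cation) and C4 of veratrole; a second electron transfer and loss of the arene proton then rearomatise ring B and leave an α-aryl iminium ion. The closest known reaction types are the anodic dehydrogenative arene–arene and phenol–arene cross-couplings in HFIP and the oxidative α-C–H functionalisation/chromone annulation cascades of o-hydroxyaryl enaminones with heteroatom or radical partners, to which a plain arene C–H partner is the new element. Ring C closes by 6-exo-trig addition of the chelated phenol oxygen to the iminium carbon to give aminal 5, from which acid-assisted β-elimination of dimethylamine delivers the chromone, the two released protons being reduced to hydrogen at the cathode. The step leaves no stereocentre: both sp3 carbons of 5 become sp2 in 6. It needs cross- over homo-coupling, mono-arylation and attack para to a methoxy group: the excess of 4 and the much higher nucleophilicity of the enaminone α-carbon compared with neutral veratrole or the prenyl alkene favour the cross-product, HFIP stabilises the radical cations and damps over-oxidation, the product should be harder to oxidise than either partner because the nitrogen lone pair is gone and ring B carries the electron-poor chromone, and C4 of veratrole is both the least hindered position and the one of largest HOMO coefficient.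

**Compound list**
1 | 2,4-dihydroxyacetophenone | CC(=O)c1ccc(O)cc1O | starting material
2 | 1-[2-hydroxy-4-(3-methylbut-2-enyloxy)phenyl]ethanone | CC(=O)c1ccc(OCC=C(C)C)cc1O | intermediate
3 | (E)-3-(dimethylamino)-1-[2-hydroxy-4-(3-methylbut-2-enyloxy)phenyl]prop-2-en-1-one | CN(C)/C=C/C(=O)c1ccc(OCC=C(C)C)cc1O | intermediate
4 | veratrole (1,2-dimethoxybenzene) | COc1ccccc1OC | starting material
5 | 2-(dimethylamino)-3-(3,4-dimethoxyphenyl)-7-(3-methylbut-2-enyloxy)chroman-4-one (mixture of stereoisomers, both centres lost on elimination; not isolated) | COc1ccc(C2C(N(C)C)Oc3cc(OCC=C(C)C)ccc3C2=O)cc1OC | intermediate
6 | 7-prenyloxy-3',4'-dimethoxyisoflavone | COc1ccc(-c2coc3cc(OCC=C(C)C)ccc3c2=O)cc1OC | target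

**Step count**
Total step count: 3. Longest linear sequence: 3 steps (1 → 2 → 3 → 6); veratrole 4 enters as a purchased partner in step 3.

**Steps most likely to fail**

Step 3 (proposed new method). The charge may be consumed by homo-coupling and oligomerisation of veratrole, the enaminone radical cation may be trapped by the prenyl alkene of a second molecule, anodically generated acid may cleave the prenyl ether in HFIP, or the product may be over-oxidised, so that cross-coupling is poor. The fallback sets out from 3 and uses known chemistry. Iodocyclisation (I2, pyridine, CHCl3, rt; electrophilic iodination of the α-carbon, ring closure and loss of dimethylamine) should give 3-iodo-7-(3-methylbut-2-enyloxy)-4H-chromen-4-one F1. Suzuki–Miyaura coupling of this iodide with commercial 3,4-dimethoxyphenylboronic acid (Pd(PPh3)4, Na2CO3, DME/H2O, 80 °C) forms the same C3–C1' bond and comes back to the route at 6.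

Step 2. The amide acetal may O-methylate the phenol, or the enaminone may cyclise prematurely to the 3-unsubstituted chromone on prolonged heating, which would remove the nucleophilic α-carbon/free phenol pair needed for the key step. The fallback sets out from 2. Claisen formylation (ethyl formate, NaH, THF, 0 °C to rt) should give the cyclic hemiacetal of the β-keto aldehyde, 2-hydroxy-7-(3-methylbut-2-enyloxy)chroman-4-one F2. Condensation of this masked keto aldehyde with dimethylamine (2 M in THF, EtOH, rt) opens it to the chelated vinylogous amide and comes back to the route at 3.

Step 1. The ambident phenoxide may be alkylated a second time at the chelated 2-OH or at ring carbon (C-prenylation), eroding the regioselectivity. The fallback sets out from 1. Mitsunobu etherification with 3-methylbut-2-en-1-ol (PPh3, DIAD, THF, 0 °C to rt) engages only the more acidic, non-chelated 4-OH and cannot C-alkylate; it comes back to the route at 2 without any new compound on the way (entry F0).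

**Further compounds**
F1 | step 3 | 3-iodo-7-(3-methylbut-2-enyloxy)-4H-chromen-4-one | O=c1c(I)coc2cc(OCC=C(C)C)ccc12
F2 | step 2 | 2-hydroxy-7-(3-methylbut-2-enyloxy)chroman-4-one (racemic hemiacetal) | O=C1CC(O)Oc2cc(OCC=C(C)C)ccc12
F0 | step 1 | none | none
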